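**Retrosynthetic overview**

1. Germacrane numbering is used: ring C1–C10, lactone C6–O–C12(=O)–C11(=C13)–C7, methyls C14 on C10 and C15 on C4; the target is (1R,3S,6R,7R,8S,10R). The enabling feature is the trans-configured (Z)-2-ene-1,4-dioxy unit O–C6–C5=C4(C15)–C3–OAc, whose C6 oxygen is the ring oxygen of the γ-lactone (O–C12–C11–C7–C6) fused to the ten-membered ring. This is the retron of a 1,4-oxidation of a ring cis,cis-1,3-diene by a carboxylate held on C7 and an external acetate.
2. Oxirane (formed last): peracid epoxidation of the (E)-C1=C10 bond of lactone 23.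
3. γ-Lactone (formed second): palladium-catalysed oxidative trans-1,4-acetoxylactonisation of triene acid 22, which forms the O–C6 bond, the C3–OAc bond, the C3 and C6 stereocentres and the (Z)-C4=C5 bond in one operation.
4. Ten-membered carbocycle (formed first): diene–ene ring-closing metathesis at C5=C6 of the acyclic ester 19.
5. 19 comes from a chromium-catalysed asymmetric 2-(alkoxycarbonyl)allylation (C7–C8) of trienal 12 with bromide 16, then Mitsunobu inversion at C8 with 3-methylbutanoic acid. 12 comes from carboalumination/alkenyl–allyl coupling (C1–C2); 16 comes from a Morita–Baylis–Hillman adduct.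

Key step: step 13

Remark (assumption): the allylation of step 9 is taken to be syn-selective, as is usual for ester-substituted (Z)-allyl halides, and the ligand enantiomer is the one that gives the 4R carbinol. The needed anti C7/C8 relationship then follows from the inversion in step 10.

**Route**

Step 1
Reactants: 1 (2Z)-3-methylpent-2-en-4-yn-1-ol
Product: 4 (2Z)-3-methyl-5-(trimethylsilyl)pent-2-en-4-yn-1-ol, via dimagnesium salt 2 (not isolated), via bis-silyl compound 3 (not isolated)
Conditions: EtMgBr (2.2 equiv), THF, 0 °C to rt; TMSCl (2.3 equiv); then 1 M aq. HCl, rt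
Reagents that add atoms: chlorotrimethylsilane, C[Si](C)(C)Cl; ethylmagnesium bromide, CC[Mg]Br (magnesium in 2 only)
Why: Two equivalents of Grignard reagent deprotonate the hydroxyl and the terminal alkyne, both sites are silylated, and only the labile Si–O bond is cleaved on acidic work-up (acetylide C-silylation); the (Z)-olefin is untouched.

Step 2
Reactants: 4 (2Z)-3-methyl-5-(trimethylsilyl)pent-2-en-4-yn-1-ol
Product: 6 [(3Z)-5-chloro-3-methylpent-3-en-1-yn-1-yl]trimethylsilane, via allylic mesylate 5 (not isolated)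
Conditions: MsCl, 2,4,6-collidine, LiCl, DMF, 0 °C
Reagents that add atoms: lithium chloride, [Li+].[Cl-]; methanesulfonyl chloride, CS(=O)(=O)Cl (in 5 only)
Why: In situ mesylation followed by SN2 displacement by chloride at the primary allylic carbon should give the allylic chloride without allylic transposition or (Z)/(E) isomerisation.

Step 3
Reactants: 7 (but-3-yn-1-yloxy)(tert-butyl)dimethylsilane; 6 [(3Z)-5-chloro-3-methylpent-3-en-1-yn-1-yl]trimethylsilane
Product: 9 tert-butyl{[(3E,6Z)-3,7-dimethyl-9-(trimethylsilyl)nona-3,6-dien-8-yn-1-yl]oxy}dimethylsilane, via alkenylalane 8 (not isolated)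
Conditions: AlMe3 (2 equiv), Cp2ZrCl2 (20 mol %), ClCH2CH2Cl, rt; then 6, Pd(PPh3)4 (5 mol %), THF, rt
Reagents that add atoms: trimethylaluminium, C[Al](C)C
Why: Zirconium-catalysed syn-carboalumination (Negishi) places the methyl group on C10 and aluminium on C1, which fixes the (E)-C1=C10 bond; zerovalent palladium then couples the alkenylalane with the allylic chloride at its primary terminus with retention of both olefin geometries (alkenyl–allyl Negishi coupling), and the silyl cap keeps the alkyne out of both events.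

Step 4
Reactants: 9 tert-butyl{[(3E,6Z)-3,7-dimethyl-9-(trimethylsilyl)nona-3,6-dien-8-yn-1-yl]oxy}dimethylsilane
Product: 10 (3E,6Z)-3,7-dimethylnona-3,6-dien-8-yn-1-ol
Conditions: TBAF (2.5 equiv), THF, 0 °C to rt
Reagents that add atoms: none
Why: Fluoride cleaves the O–Si bond of the silyl ether and the C(sp)–Si bond in one operation (fluoride desilylation); the olefins are inert.

Step 5
Reactants: 10 (3E,6Z)-3,7-dimethylnona-3,6-dien-8-yn-1-ol
Product: 11 (3E,6Z)-3,7-dimethylnona-3,6,8-trien-1-ol
Conditions: H2 (1 atm), Pd/CaCO3 poisoned with Pb(OAc)2 (Lindlar catalyst), quinoline, EtOAc, rt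
Reagents that add atoms: none
Why: Lindlar semihydrogenation should reduce only the terminal alkyne to a vinyl group, which completes the (Z)-configured 3-methyl-1,3-diene; the trisubstituted olefins are not hydrogenated on the poisoned catalyst.

Step 6
Reactants: 11 (3E,6Z)-3,7-dimethylnona-3,6,8-trien-1-ol
Product: 12 (3E,6Z)-3,7-dimethylnona-3,6,8-trienal
Conditions: Dess–Martin periodinane, NaHCO3, CH2Cl2, 0 °C; used at once
Reagents that add atoms: none
Why: Buffered Dess–Martin oxidation should give the β,γ-unsaturated aldehyde without migration of the C1=C10 bond into conjugation.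

Step 7
Reactants: 13 tert-butyl prop-2-enoate; 14 (2E)-but-2-enal
Product: 15 tert-butyl (4E)-3-hydroxy-2-methylidenehex-4-enoate (racemic)
Conditions: DABCO (0.5 equiv), neat, rt
Reagents that add atoms: none
Why: Morita–Baylis–Hillman reaction: the amine-bound acrylate enolate adds 1,2 to the enal; the carbinol stereocentre is racemic and is erased in step 8.

Step 8
Reactants: 15 tert-butyl (4E)-3-hydroxy-2-methylidenehex-4-enoate
Product: 16 tert-butyl (2Z,4E)-2-(bromomethyl)hexa-2,4-dienoate
Conditions: NBS, Me2S, CH2Cl2, 0 °C to rt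
Reagents that add atoms: N-bromosuccinimide, O=C1CCC(=O)N1Br
Why: Corey–Kim-type bromination of the Baylis–Hillman alcohol proceeds with SN2′ transposition to the conjugated primary allylic bromide, the thermodynamically preferred (2Z) isomer (propenyl trans to the ester).

Step 9
Reactants: 12 (3E,6Z)-3,7-dimethylnona-3,6,8-trienal; 16 tert-butyl (2Z,4E)-2-(bromomethyl)hexa-2,4-dienoate
Product: 18 tert-butyl (3R,4R,6E,9Z)-4-hydroxy-6,10-dimethyl-2-methylidene-3-[(1E)-prop-1-en-1-yl]dodeca-6,9,11-trienoate, via silyl ether 17 (not isolated)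
Conditions: CrCl2 (10 mol %), tridentate carbazole bis(oxazoline) ligand (12 mol %), Mn powder, TMSCl, THF, rt; then citric acid, MeOH, rt
Reagents that add atoms: chlorotrimethylsilane, C[Si](C)(C)Cl (silicon in 17 only)
Why: Catalytic asymmetric Nozaki–Hiyama–Kishi 2-(alkoxycarbonyl)allylation: the primary allylchromium species (trivalent chromium) adds through its γ-carbon (C7) in a closed chair transition state with the propenyl group, cis to the CH2–Cr carbon, axial, which gives the syn C7/C8 relationship, while the chiral ligand selects the aldehyde face (C8 = R, hence C7 = R); the tert-butyl ester prevents lactonisation and silylation turns over the catalyst.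

Step 10
Reactants: 18 tert-butyl (3R,4R,6E,9Z)-4-hydroxy-6,10-dimethyl-2-methylidene-3-[(1E)-prop-1-en-1-yl]dodeca-6,9,11-trienoate
Product: 19 tert-butyl (3R,4S,6E,9Z)-6,10-dimethyl-2-methylidene-4-[(3-methylbutanoyl)oxy]-3-[(1E)-prop-1-en-1-yl]dodeca-6,9,11-trienoate
Conditions: PPh3, DIAD (betaine formed first at 0 °C), 3-methylbutanoic acid, toluene, 0 °C to rt
Reagents that add atoms: 3-methylbutanoic acid, CC(C)CC(=O)O
Why: Mitsunobu esterification: SN2 displacement of the oxyphosphonium group by 3-methylbutanoate inverts C8 (4R to 4S), so the ester and the required anti C7/C8 relationship are installed together.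

Step 11
Reactants: 19 tert-butyl (3R,4S,6E,9Z)-6,10-dimethyl-2-methylidene-4-[(3-methylbutanoyl)oxy]-3-[(1E)-prop-1-en-1-yl]dodeca-6,9,11-trienoate
Product: 20 tert-butyl 2-[(1R,2Z,4Z,7E,10S)-4,8-dimethyl-10-[(3-methylbutanoyl)oxy]cyclodeca-2,4,7-trien-1-yl]prop-2-enoate
Conditions: second-generation Grubbs catalyst RuCl2(=CHPh)(PCy3)(H2IMes) (10 mol %), CH2Cl2 (0.5 mM), 40 °C
Reagents that add atoms: none
Why: Diene–ene ring-closing metathesis with loss of propene closes the ten-membered ring at C5=C6; the (Z) geometry is the one a ring already holding an (E)-trisubstituted olefin can accommodate, and the 1,1-disubstituted acrylate and the trisubstituted olefins are poor metathesis partners.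

Step 12
Reactants: 20 tert-butyl 2-[(1R,2Z,4Z,7E,10S)-4,8-dimethyl-10-[(3-methylbutanoyl)oxy]cyclodeca-2,4,7-trien-1-yl]prop-2-enoate
Product: 22 2-[(1R,2Z,4Z,7E,10S)-4,8-dimethyl-10-[(3-methylbutanoyl)oxy]cyclodeca-2,4,7-trien-1-yl]prop-2-enoic acid, via silyl ester 21 (not isolated)
Conditions: TMSOTf, 2,6-lutidine, CH2Cl2, 0 °C; then aq. pH 4 buffer
Reagents that add atoms: trimethylsilyl trifluoromethanesulfonate, C[Si](C)(C)OS(=O)(=O)C(F)(F)F (silicon in 21 only)
Why: Silyl triflate-mediated cleavage of the tert-butyl ester (loss of 2-methylpropene from the O-silylated ester) under buffered aprotic conditions should spare the acid-sensitive triene and the secondary ester; the silyl ester hydrolyses on work-up.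

Step 13
Reactants: 22 2-[(1R,2Z,4Z,7E,10S)-4,8-dimethyl-10-[(3-methylbutanoyl)oxy]cyclodeca-2,4,7-trien-1-yl]prop-2-enoic acid
Product: 23 (3S,6R,7R,8S)-3-acetoxy-8-(3-methylbutanoyloxy)germacra-1(10)E,4Z,11(13)-trien-12,6-olide
Conditions: Pd(OAc)2 (10 mol %), 1,4-benzoquinone (20 mol %), MnO2 (2 equiv), AcOH–acetone (1:4), 20 °C, chloride-free
Reagents that add atoms: acetic acid, CC(=O)O
Why: Divalent palladium binds the cis,cis-diene C3=C4–C5=C6 on the face away from the C7 side chain, the carboxylate attacks C6 anti to the metal to give a π-allylpalladium over C3–C5, acetate bound to the same metal then migrates to C3 on the metal face, and the zerovalent palladium set free is reoxidised by benzoquinone/MnO2. The closest known reaction type is the palladium-catalysed stereocontrolled 1,4-acetoxylactonisation of dienylacetic acids (intramolecular 1,4-oxidation of conjugated dienes). The γ-lactone closes in the 5-exo-trig mode through the O–C6 bond. C6 is controlled by the C7 stereocentre, because allylic 1,3-strain across the cis C5=C6 bond keeps H7 in the diene plane so that C11 delivers the carboxylate to the face giving the 6,7-trans fusion (6R), and C3 (3S) is controlled by the metal, which stands anti to the new C6–O bond and passes acetate to its own face (trans-1,4). The (Z)-C4=C5 geometry follows from the ring-bound anti,anti π-allyl, which cannot undergo syn–anti exchange inside the ten-membered ring. The step needs site selectivity for the diene over the isolated C1=C10 and the acrylic C11=C13 bonds (secured by diene coordination and the electron-poor acrylate), 1,4- over 1,2-attack (secured by the inductive effect of the C6 oxygen) and trans- over cis-addition (secured by excluding chloride).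

Step 14
Reactants: 23 (3S,6R,7R,8S)-3-acetoxy-8-(3-methylbutanoyloxy)germacra-1(10)E,4Z,11(13)-trien-12,6-olide
Product: 24 (1R,3S,6R,7R,8S,10R)-3-acetoxy-1,10-epoxy-8-(3-methylbutanoyloxy)germacra-4Z,11(13)-dien-12,6-olide (CNP0157657.1)
Conditions: mCPBA (1.05 equiv), NaHCO3, CH2Cl2, −20 to 0 °C
Reagents that add atoms: 3-chloroperoxybenzoic acid, O=C(OO)c1cccc(Cl)c1
Why: Prilezhaev epoxidation: the electron-rich (E)-C1=C10 bond should react in preference to C4=C5, which is deactivated by two allylic acyloxy groups, and to the electron-poor methylene lactone; attack on the outer face of the trans double bond in the ground-state conformer is expected to give the trans (1R,10R)-epoxide.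

**Compound list**

1 | (2Z)-3-methylpent-2-en-4-yn-1-ol | C#C/C(C)=C\CO | starting material
2 | bromomagnesium (2Z)-5-(bromomagnesio)-3-methylpent-2-en-4-yn-1-olate | Br[Mg]C#C/C(C)=C\CO[Mg]Br | intermediate (not isolated)
3 | trimethyl{[(2Z)-3-methyl-5-(trimethylsilyl)pent-2-en-4-yn-1-yl]oxy}silane | C[Si](C)(C)C#C/C(C)=C\CO[Si](C)(C)C | intermediate (not isolated)
4 | (2Z)-3-methyl-5-(trimethylsilyl)pent-2-en-4-yn-1-ol | C[Si](C)(C)C#C/C(C)=C\CO | intermediate
5 | (2Z)-3-methyl-5-(trimethylsilyl)pent-2-en-4-yn-1-yl methanesulfonate | C[Si](C)(C)C#C/C(C)=C\COS(C)(=O)=O | intermediate (not isolated)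
6 | [(3Z)-5-chloro-3-methylpent-3-en-1-yn-1-yl]trimethylsilane | C[Si](C)(C)C#C/C(C)=C\CCl | intermediate
7 | (but-3-yn-1-yloxy)(tert-butyl)dimethylsilane | C#CCCO[Si](C)(C)C(C)(C)C | starting material
8 | [(1E)-4-{[tert-butyl(dimethyl)silyl]oxy}-2-methylbut-1-en-1-yl]dimethylalane | C[Al](C)/C=C(\C)CCO[Si](C)(C)C(C)(C)C | intermediate (not isolated)
9 | tert-butyl{[(3E,6Z)-3,7-dimethyl-9-(trimethylsilyl)nona-3,6-dien-8-yn-1-yl]oxy}dimethylsilane | C[Si](C)(C)C#C/C(C)=C\C/C=C(\C)CCO[Si](C)(C)C(C)(C)C | intermediate
10 | (3E,6Z)-3,7-dimethylnona-3,6-dien-8-yn-1-ol | C#C/C(C)=C\C/C=C(\C)CCO | intermediate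
11 | (3E,6Z)-3,7-dimethylnona-3,6,8-trien-1-ol | C=C/C(C)=C\C/C=C(\C)CCO | intermediate
12 | (3E,6Z)-3,7-dimethylnona-3,6,8-trienal | C=C/C(C)=C\C/C=C(\C)CC=O | intermediate
13 | tert-butyl prop-2-enoate | C=CC(=O)OC(C)(C)C | starting material
14 | (2E)-but-2-enal | C/C=C/C=O | starting material
15 | tert-butyl (4E)-3-hydroxy-2-methylidenehex-4-enoate (racemic) | C/C=C/C(O)C(=C)C(=O)OC(C)(C)C | intermediate
16 | tert-butyl (2Z,4E)-2-(bromomethyl)hexa-2,4-dienoate | C/C=C/C=C(\CBr)C(=O)OC(C)(C)C | intermediate
17 | tert-butyl (3R,4R,6E,9Z)-6,10-dimethyl-2-methylidene-3-[(1E)-prop-1-en-1-yl]-4-[(trimethylsilyl)oxy]dodeca-6,9,11-trienoate | C=C(C(=O)OC(C)(C)C)[C@@H](/C=C/C)[C@H](O[Si](C)(C)C)C/C(C)=C/C/C=C(C)\C=C | intermediate (not isolated)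
18 | tert-butyl (3R,4R,6E,9Z)-4-hydroxy-6,10-dimethyl-2-methylidene-3-[(1E)-prop-1-en-1-yl]dodeca-6,9,11-trienoate | C=C(C(=O)OC(C)(C)C)[C@@H](/C=C/C)[C@H](O)C/C(C)=C/C/C=C(C)\C=C | intermediate
19 | tert-butyl (3R,4S,6E,9Z)-6,10-dimethyl-2-methylidene-4-[(3-methylbutanoyl)oxy]-3-[(1E)-prop-1-en-1-yl]dodeca-6,9,11-trienoate | C=C(C(=O)OC(C)(C)C)[C@@H](/C=C/C)[C@@H](OC(=O)CC(C)C)C/C(C)=C/C/C=C(C)\C=C | intermediate
20 | tert-butyl 2-[(1R,2Z,4Z,7E,10S)-4,8-dimethyl-10-[(3-methylbutanoyl)oxy]cyclodeca-2,4,7-trien-1-yl]prop-2-enoate | C=C(C(=O)OC(C)(C)C)[C@H]1/C=C\C(C)=C/C/C=C(\C)C[C@@H]1OC(=O)CC(C)C | intermediate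
21 | trimethylsilyl 2-[(1R,2Z,4Z,7E,10S)-4,8-dimethyl-10-[(3-methylbutanoyl)oxy]cyclodeca-2,4,7-trien-1-yl]prop-2-enoate | C=C(C(=O)O[Si](C)(C)C)[C@H]1/C=C\C(C)=C/C/C=C(\C)C[C@@H]1OC(=O)CC(C)C | intermediate (not isolated)
22 | 2-[(1R,2Z,4Z,7E,10S)-4,8-dimethyl-10-[(3-methylbutanoyl)oxy]cyclodeca-2,4,7-trien-1-yl]prop-2-enoic acid | C=C(C(=O)O)[C@H]1/C=C\C(C)=C/C/C=C(\C)C[C@@H]1OC(=O)CC(C)C | intermediate
23 | (3S,6R,7R,8S)-3-acetoxy-8-(3-methylbutanoyloxy)germacra-1(10)E,4Z,11(13)-trien-12,6-olide | C=C1C(=O)O[C@@H]2/C=C(/C)[C@@H](OC(C)=O)C/C=C(\C)C[C@H](OC(=O)CC(C)C)[C@@H]12 | intermediate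
24 | (1R,3S,6R,7R,8S,10R)-3-acetoxy-1,10-epoxy-8-(3-methylbutanoyloxy)germacra-4Z,11(13)-dien-12,6-olide | C=C1C(=O)O[C@@H]2/C=C(/C)[C@@H](OC(C)=O)C[C@H]3O[C@]3(C)C[C@H](OC(=O)CC(C)C)[C@@H]12 | target

**Step count and risks**

Total step count: 14. Longest linear sequence: 12 steps (steps 1–6 and 9–14).

Steps most likely to fail:

1. Step 11 (ring-closing metathesis). Intermolecular metathesis may outrun closure of the strained ten-membered ring, the (E)-C5=C6 isomer may form, or metathesis at the internal C3=C4 bond may contract the ring. The fallback sets out from 18 and returns at 22. Acid-catalysed lactonisation of 18 (CSA, toluene, 60 °C) should give the cis-fused α-methylene-γ-lactone F1, in which the propenyl group on C7 and the trienyl chain on C8 stand cis on a five-membered ring. Ring-closing metathesis on this template should give the macrocyclic cis-8,12-lactone F2 more readily than on the open chain. Saponification (LiOH, THF–H2O) and alkylation of the carboxylate (allyl bromide, Cs2CO3, DMF) should give the hydroxy allyl ester F3. Mitsunobu esterification with 3-methylbutanoic acid inverts C8 and gives the allyl ester F4. Pd(PPh3)4 and morpholine then remove the allyl group, and the route is rejoined at 22.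

2. Step 9 (asymmetric allylation). Enantioface control or syn selectivity may erode with the γ-dienyl chromium reagent, and the β,γ-unsaturated aldehyde may slip into conjugation. The fallback sets out from 16 and returns at 18. Copper-catalysed borylation of 16 (B2pin2, CuCl, KOtBu, THF) should give the allylboronate F5 with the olefin geometry kept. Its addition to 12 under catalysis by a chiral BINOL-derived phosphoric acid runs through a closed six-membered transition state whose relative topicity is fixed by the configurationally stable boronate (propenyl cis to the CH2–B carbon, hence syn) and whose face selectivity comes from the acid. Aqueous work-up gives 18.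

3. Step 13 (key step). The carboxylate may be delivered to the wrong face of C6 (cis-fused lactone), the trans-1,4 sense may be lost through external acetate attack, or the diene may be consumed by cycloaddition with the quinone. The fallback sets out from 22 and returns at 23. Iodolactonisation of 22 under equilibrating conditions (I2, MeCN, 0 °C) should give the 6,7-trans iodolactone F6 by anti addition across C5=C6. Displacement of the allylic iodide by acetate (KOAc, 18-crown-6, DMF) in the syn-SN2′ mode places the acetate on C3 on the face of the departing iodide, that is trans to the lactone oxygen, moves the double bond to C4=C5 and gives 23.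

Further compounds
F1 | step 11 | (4R,5R)-5-[(2E,5Z)-2,6-dimethylocta-2,5,7-trien-1-yl]-3-methylidene-4-[(1E)-prop-1-en-1-yl]oxolan-2-one | C=C1C(=O)O[C@H](C/C(C)=C/C/C=C(C)\C=C)[C@@H]1/C=C/C
F2 | step 11 | (7R,8R)-germacra-1(10)E,3Z,5Z,11(13)-tetraen-12,8-olide (cis-fused) | C=C1C(=O)O[C@@H]2C/C(C)=C/C/C=C(C)\C=C/[C@H]12
F3 | step 11 | prop-2-en-1-yl 2-[(1R,2Z,4Z,7E,10R)-10-hydroxy-4,8-dimethylcyclodeca-2,4,7-trien-1-yl]prop-2-enoate | C=C(C(=O)OCC=C)[C@H]1/C=C\C(C)=C/C/C=C(\C)C[C@H]1O
F4 | step 11 | prop-2-en-1-yl 2-[(1R,2Z,4Z,7E,10S)-4,8-dimethyl-10-[(3-methylbutanoyl)oxy]cyclodeca-2,4,7-trien-1-yl]prop-2-enoate | C=C(C(=O)OCC=C)[C@H]1/C=C\C(C)=C/C/C=C(\C)C[C@@H]1OC(=O)CC(C)C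
F5 | step 9 | tert-butyl (2E,4E)-2-[(4,4,5,5-tetramethyl-1,3,2-dioxaborolan-2-yl)methyl]hexa-2,4-dienoate | C/C=C/C=C(\CB1OC(C)(C)C(C)(C)O1)C(=O)OC(C)(C)C
F6 | step 13 | (5S,6S,7R,8S)-5-iodo-8-(3-methylbutanoyloxy)germacra-1(10)E,3Z,11(13)-trien-12,6-olide | C=C1C(=O)O[C@@H]2[C@@H](I)/C(C)=C\C/C=C(\C)C[C@H](OC(=O)CC(C)C)[C@@H]12
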